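## The problem

Atom labels follow the chromanone numbering of the target (O1, C2, C3, C4, C4a, C5–C8, C8a); the octanoic acid carbons are C1'–C8'.

- The benzene ring C4a–C8a is fully substituted. Three oxygens (ring O1 on C8a, the chelated OH on C5, the methyl ether on C7) alternate with three different carbon groups (the C4 ketone on C4a, the stereogenic C3' on C6, prenyl on C8).
- Every aryl–carbon bond is an ordinary Friedel–Crafts bond to a phloroglucinol, so the difficulty is site control, not polarity. In any stepwise acylation, alkylation or O-alkylation two or three near-equivalent positions compete.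
- The benzylic centre C3' (R) sits between two ortho oxygens and is insulated by the arene from C2 (S) and C3 (R). No relay is possible, so two independent stereocontrolled events are needed and every error appears as a diastereomer.
- The 2,3-dimethylchroman-4-one is cis, the less stable arrangement. C3 is alpha to the ketone and C2–O1 is the bond of a beta-aryloxy ketone, so base or warm acid drifts to trans by enolisation or ring opening and re-closure. The ring must be closed late under kinetic control, and nothing basic may follow.
- The prenyl group rules out hydrogenation and strong protic or Lewis acids. The carboxylic acid must therefore be unmasked under near-neutral conditions.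
- Two features of the target make the key step possible. First, C4a and C7 lie on a local twofold axis of the arene: with free OH on both C5 and C8a and hydrogen on both C6 and C8, the core is a 2,6-dihydroxy-4-methoxyphenyl ketone with two equivalent OH groups and two equivalent ring CH positions. Second, O5 and C1' are in a 1,6-relationship (O5–C5–C6–C3'–C2'–C1'), a latent six-membered lactone (dihydrocoumarin ring) that is absent from the target.

## Retrosynthesis

**21 from 19 (via 20).** The bond O5–C1' is added, giving the tricyclic keto lactone 19. The lactone is a temporary ring that masks the acid and the C5 oxygen. Because it is an aryl ester it can be opened by a neutral acyl–oxygen cleavage, through the stannyl ester 20, after the epimerisable cis-chromanone is in place. The forward step must leave C3 untouched.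

**19 from 18.** The O1–C2 bond is cut. The forward reaction is an intramolecular Mitsunobu etherification of the anti-aldol 18, with inversion at the carbinol carbon, which gives the cis ring directly. The alternative cut, oxa-Michael closure of an enone, is reversible and leads to the trans isomer. While the lactone is closed, the oxygen on C8a is the only phenol next to the ketone, so the ring can close in one direction only. This is the second duty of the temporary ring.

**18 from 17, 16, and 12 + 15.** The C8–CH2 bond of the prenyl group is cut. The bond is formed by a [3,3] shift from the oxygen on C8a: phenol 12 is O-alkylated to the 1,1-dimethylallyl ether 16, and 16 rearranges to 17. The only free ortho position of that oxygen is C8, so direct C-prenylation with its O/C and linear/branched ambiguities is avoided. The same oxygen then serves as the ring oxygen O1. Desilylation of 17 gives 18. Carbonate 15 comes from alcohol 13 via alkoxide 14.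

**12 from 10 + 11 (key disconnection).** The C6–C3' bond and the O5–C1' bond are cut together. The precursor 10 has no ring stereocentre, no lactone, two equivalent phenols and two equivalent ring CH positions. A carbene-catalysed Claisen-type annulation with ynal 11 must do four things at once:
- form the hindered aryl–C(sp3) bond;
- set C3' (R) under catalyst control;
- break the local symmetry so that all three oxygens and both remaining ring positions become different;
- install the temporary lactone.

Stepwise Friedel–Crafts alkylation followed by later resolution of the oxygens would need protecting groups and would leave the stereocentre unsolved.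

**10 from 9, and 9 from 7 (via 8) + 5.** The C4a–C4 bond is cut. The bis-MOM ether 7 is lithiated at the one CH flanked by two MOM ethers to give 8, which is acylated by the Weinreb amide 5. This places the acyl group on the symmetry axis, which electrophilic acylation of 6 would not do. Acidic removal of the MOM groups from 9 gives 10.

**5 from 4, 3 and 1 (via 2); 7 from 6.** Both chromanone stereocentres are bought as one unit. The C3 hydroxyl centre of ester 1 directs anti-methylation through dianion 2 to give 3. Aminolysis (4) and silylation (5) follow. The anti relationship is exactly what the inverting ring closure needs for a cis product. Ether 7 is the bis-MOM derivative of the commercial diphenol 6.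

## Roads not taken

**Alternative 1 (the most obvious):** the three aryl–carbon bonds are made stepwise on a coumarin and the benzylic centre is set last.
- Route: Pechmann condensation of the parent triphenol with a C8 beta-keto ester gives 5,7-dihydroxy-4-pentylcoumarin A1. C-acylation with a tigloyl electrophile and oxa-Michael closure, C-prenylation and O-methylation lead to the coumarin–chromanone A2.
- Forward key step: enantioselective 1,4-reduction of the coumarin C3=C4 bond of A2, then lactone hydrolysis.
- Why the chosen plan is better: each substitution on A1 faces a C6/C8 and an O/C choice. The oxa-Michael closure gives the chromanone as a racemic mixture that favours trans. The reduction would have to work on a trisubstituted 4-alkylcoumarin with a peri methoxy group beside an aryl ketone, and would be followed by a basic hydrolysis that epimerises C3. None of the three stereocentres is controlled relative to the others.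

**Alternative 2:** only the C6–C3' bond is cut.
- Forward key step: rhodium-catalysed asymmetric 1,4-addition of the arylboronic acid A3 to tert-butyl (E)-oct-2-enoate A4, giving ester A5.
- Why the chosen plan is better: A3 is a 2,6-dioxygenated arylboronic acid, a class that protodeboronates readily and inserts slowly. It must first be assembled as a regiodefined, fully protected pentasubstituted arene. The acyl group and the chromanone would then have to be introduced afterwards on a ring that already carries the acid-labile prenyl group. The symmetry of the core is not used and several protecting-group steps are added.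

**Alternative 3:** no skeletal bond is cut; all three stereocentres are created at once.
- Forward key step: double asymmetric conjugate reduction of the flat coumarin–chromone A6 (coumarin C3=C4 and chromone C2=C3), with the cis relationship coming from syn delivery of hydrogen or from kinetic protonation.
- Why the chosen plan is better: the precursor is attractive because it is achiral, but one catalyst would have to reduce two electronically different, hindered double bonds with high face selectivity, one of them a tetrasubstituted vinylogous ester. It would also have to spare the prenyl group and both carbonyl groups. Four stereoisomers are possible and the basic lactone hydrolysis remains. In the chosen plan each stereocentre has its own well-precedented control element.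

Key step: step 7

Remark: the sense of induction of the triazolium catalyst with phenol 10 is assumed by analogy with the known enol and naphthol annulations and must be confirmed. Wherever the catalyst is named, the antipode that gives 4R is meant. Catalyst-bound species of catalytic cycles carry no compound numbers.

## Route

Step 1
Reactants: 1 methyl (R)-3-hydroxybutanoate
Product: 3 methyl (2R,3R)-3-hydroxy-2-methylbutanoate, via dilithio alkoxide-enolate 2 (not isolated)
Conditions: LiN(iPr)2 (2.2 equiv), THF, −78 → −20 °C; MeI, DMPU, −78 → −10 °C; AcOH quench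
Reagents that add atoms: iodomethane, CI
Why: Fráter–Seebach alkylation; the chelated dianion 2 is methylated on the face away from the C3 methyl group, which sets C2 (R) anti to the purchased C3 (R) centre.

Step 2
Reactants: 3 methyl (2R,3R)-3-hydroxy-2-methylbutanoate
Product: 4 (2R,3R)-3-hydroxy-N-methoxy-N,2-dimethylbutanamide
Conditions: MeNH(OMe)·HCl, iPrMgCl, THF, −20 → 0 °C
Reagents that add atoms: N,O-dimethylhydroxylamine hydrochloride, CNOC.Cl
Why: Weinreb amide formation by magnesium amide aminolysis of the ester; the alcohol is masked as its magnesium alkoxide and the low temperature should keep the alpha centre from enolising.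

Step 3
Reactants: 4 (2R,3R)-3-hydroxy-N-methoxy-N,2-dimethylbutanamide
Product: 5 (2R,3R)-3-[(tert-butyldiphenylsilyl)oxy]-N-methoxy-N,2-dimethylbutanamide
Conditions: TBDPSCl, imidazole, DMAP (cat.), DMF, 40 °C
Reagents that add atoms: tert-butyl(chloro)diphenylsilane, CC(C)(C)[Si](Cl)(c1ccccc1)c1ccccc1
Why: Standard silylation; the TBDPS ether is chosen because it must survive the acidic MOM cleavage of step 6 and keep the side-chain oxygen out of the acyl transfer of step 7.

Step 4
Reactants: 6 5-methoxybenzene-1,3-diol
Product: 7 1-methoxy-3,5-bis(methoxymethoxy)benzene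
Conditions: MOMCl, iPr2NEt, CH2Cl2, 0 °C → rt
Reagents that add atoms: chloromethyl methyl ether, COCCl
Why: Bis-acetalisation of the two phenols; the MOM ethers are the strongest available ortho directors for step 5 and are removable with mild acid.

Step 5
Reactants: 7 1-methoxy-3,5-bis(methoxymethoxy)benzene; 5 (2R,3R)-3-[(tert-butyldiphenylsilyl)oxy]-N-methoxy-N,2-dimethylbutanamide
Product: 9 (2R,3R)-3-[(tert-butyldiphenylsilyl)oxy]-1-[4-methoxy-2,6-bis(methoxymethoxy)phenyl]-2-methylbutan-1-one, via aryllithium 8 (not isolated)
Conditions: n-BuLi, THF, 0 °C; then 5, −78 → 0 °C; aq NH4Cl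
Reagents that add atoms: none
Why: Directed ortho-metalation occurs at the CH flanked by two cooperating MOM ethers in preference to the CH next to the weaker methoxy director; acyl substitution on the Weinreb amide passes through a chelated tetrahedral adduct that collapses only on quench, so no second addition and no exposure of the alpha centre to base is expected.

Step 6
Reactants: 9 (2R,3R)-3-[(tert-butyldiphenylsilyl)oxy]-1-[4-methoxy-2,6-bis(methoxymethoxy)phenyl]-2-methylbutan-1-one
Product: 10 (2R,3R)-3-[(tert-butyldiphenylsilyl)oxy]-1-(2,6-dihydroxy-4-methoxyphenyl)-2-methylbutan-1-one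
Conditions: HCl (1 M), MeOH/THF, 40 °C
Reagents that add atoms: none
Why: Acid-catalysed acetal cleavage; aryl MOM ethers ortho to a ketone are especially labile, while the secondary TBDPS ether and the beta-silyloxy ketone should tolerate dilute acid.

Step 7
Reactants: 10 (2R,3R)-3-[(tert-butyldiphenylsilyl)oxy]-1-(2,6-dihydroxy-4-methoxyphenyl)-2-methylbutan-1-one; 11 oct-2-ynal
Product: 12 (4R)-8-{(2R,3R)-3-[(tert-butyldiphenylsilyl)oxy]-2-methylbutanoyl}-7-hydroxy-5-methoxy-4-pentylchroman-2-one
Conditions: 11 (1.2 equiv), aminoindanol-derived N-mesityl triazolium chloride (2-mesityl-5a,10b-dihydro-4H,6H-indeno[2,1-b][1,2,4]triazolo[4,3-d][1,4]oxazin-2-ium chloride, 10 mol %), toluene, 40 °C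
Reagents that add atoms: none
Why: The free carbene adds to ynal 11 and internal redox gives the catalyst-bound (E)-alpha,beta-unsaturated acyl azolium; a chelated phenol of 10, a vinylogous acid like the kojic acids and naphthols known in this reaction, adds to the acyl carbon and the hemiacetal undergoes a [3,3] shift that joins the beta carbon to the neighbouring ring CH, or the ring carbon attacks the beta carbon directly, both paths leading to the same saturated acyl azolium. The closest known reaction type is the carbene-catalysed enantioselective Coates–Claisen annulation of ynals or enals with enols and naphthols to 3,4-dihydropyran-2-ones. The lactone ring closes by 6-exo-trig acyl substitution of the ortho phenol on the acyl azolium, which releases the carbene. The one new stereocentre (C4, R) is set by the chiral triazolylidene, which shields one face of the enoyl unit; the remote silyloxy chain should have no influence, and because it is enantiopure any 4S material is a diastereomer that chromatography can remove. Site selectivity needs no control, since the two OH groups and the two ring CH positions of 10 are equivalent through the local twofold axis and lactonisation is possible only onto the OH next to the carbon attacked. Mono-annulation is secured by the stoichiometry and by the lower nucleophilicity of the ring once one phenol has become an aryl ester. The internal redox of the ynal makes the step free of oxidant and by-product.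

Step 8
Reactants: 13 2-methylbut-3-en-2-ol
Product: 15 tert-butyl 2-methylbut-3-en-2-yl carbonate, via lithium 2-methylbut-3-en-2-olate 14 (not isolated)
Conditions: n-BuLi, THF, −78 → 0 °C; Boc2O, 0 °C → rt; aq NH4Cl
Reagents that add atoms: di-tert-butyl dicarbonate, CC(C)(C)OC(=O)OC(=O)OC(C)(C)C
Why: Acylation of the tertiary alkoxide by the dicarbonate, a standard preparation of tertiary allylic carbonates.

Step 9
Reactants: 12 (4R)-8-{(2R,3R)-3-[(tert-butyldiphenylsilyl)oxy]-2-methylbutanoyl}-7-hydroxy-5-methoxy-4-pentylchroman-2-one; 15 tert-butyl 2-methylbut-3-en-2-yl carbonate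
Product: 16 (4R)-8-{(2R,3R)-3-[(tert-butyldiphenylsilyl)oxy]-2-methylbutanoyl}-5-methoxy-7-[(2-methylbut-3-en-2-yl)oxy]-4-pentylchroman-2-one
Conditions: 15 (1.5 equiv), Pd(PPh3)4 (5 mol %), THF, 0 °C
Reagents that add atoms: none
Why: Decarboxylative Tsuji–Trost O-allylation; ionisation of 15 by zerovalent palladium gives a 1,1-dimethylallyl palladium cation and tert-butoxide, which deprotonates the only phenol, and the phenoxide attacks the more substituted terminus under kinetic control at low temperature to give the tertiary ether.

Step 10
Reactants: 16 (4R)-8-{(2R,3R)-3-[(tert-butyldiphenylsilyl)oxy]-2-methylbutanoyl}-5-methoxy-7-[(2-methylbut-3-en-2-yl)oxy]-4-pentylchroman-2-one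
Product: 17 (4R)-8-{(2R,3R)-3-[(tert-butyldiphenylsilyl)oxy]-2-methylbutanoyl}-7-hydroxy-5-methoxy-6-(3-methylbut-2-en-1-yl)-4-pentylchroman-2-one
Conditions: toluene, 110 °C
Reagents that add atoms: none
Why: Aromatic Claisen rearrangement; the [3,3] shift inverts the allyl unit so the tertiary ether delivers the linear prenyl group, and it can end only at C6 because the other ortho carbon carries the acyl group; rearomatisation returns the chelated phenol.

Step 11
Reactants: 17 (4R)-8-{(2R,3R)-3-[(tert-butyldiphenylsilyl)oxy]-2-methylbutanoyl}-7-hydroxy-5-methoxy-6-(3-methylbut-2-en-1-yl)-4-pentylchroman-2-one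
Product: 18 (4R)-7-hydroxy-8-[(2R,3R)-3-hydroxy-2-methylbutanoyl]-5-methoxy-6-(3-methylbut-2-en-1-yl)-4-pentylchroman-2-one
Conditions: HF·pyridine, pyridine, THF, 0 °C → rt
Reagents that add atoms: none
Why: Buffered fluoride desilylation; the weakly acidic medium should avoid the retro-aldol, elimination and alpha-epimerisation that basic fluoride could cause, and leaves the lactone and the prenyl group alone.

Step 12
Reactants: 18 (4R)-7-hydroxy-8-[(2R,3R)-3-hydroxy-2-methylbutanoyl]-5-methoxy-6-(3-methylbut-2-en-1-yl)-4-pentylchroman-2-one
Product: 19 tricyclic keto lactone: (4R)-5-methoxy-6-(3-methylbut-2-en-1-yl)-4-pentylchroman-2-one with a (2S,3R)-cis-2,3-dimethyl-2,3-dihydropyran-4-one ring fused across C7–C8 (ring oxygen on C7, ketone carbon on C8)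
Conditions: PPh3, DIAD, THF, 0 °C → rt
Reagents that add atoms: none
Why: Intramolecular Mitsunobu etherification; the acidic chelated phenol, the only one present because the other ortho oxygen is held in the lactone, displaces the activated secondary alcohol by 6-exo-tet attack with inversion, turning the (3R) carbinol into C2 (S) while the alpha centre (R) is untouched, so the anti-aldol gives the cis ring.

Step 13
Reactants: 19 tricyclic keto lactone
Product: 21 (3R)-3-[(2S,3R)-5-hydroxy-7-methoxy-2,3-dimethyl-8-(3-methylbut-2-en-1-yl)-4-oxo-3,4-dihydro-2H-chromen-6-yl]octanoic acid, via trimethylstannyl ester 20 (not isolated)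
Conditions: Me3SnOH, 1,2-dichloroethane, 60 °C; then 0.1 M HCl, 0 °C
Reagents that add atoms: trimethyltin hydroxide, C[Sn](C)(C)O
Why: Tin hydroxide acyl–oxygen cleavage of the aryl lactone, chosen over hydroxide because it is nearly neutral and should spare the epimerisable C3; the released phenol is held open by its hydrogen bond to the C4 ketone and cold dilute acid frees the acid from 20.

## Compound list

1 | methyl (R)-3-hydroxybutanoate | COC(=O)C[C@@H](C)O | starting material
2 | dilithio alkoxide-enolate of 1 | CO/C(O[Li])=C/[C@@H](C)O[Li] | intermediate (not isolated)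
3 | methyl (2R,3R)-3-hydroxy-2-methylbutanoate | COC(=O)[C@H](C)[C@@H](C)O | intermediate
4 | (2R,3R)-3-hydroxy-N-methoxy-N,2-dimethylbutanamide | CON(C)C(=O)[C@H](C)[C@@H](C)O | intermediate
5 | (2R,3R)-3-[(tert-butyldiphenylsilyl)oxy]-N-methoxy-N,2-dimethylbutanamide | CON(C)C(=O)[C@H](C)[C@@H](C)O[Si](c1ccccc1)(c1ccccc1)C(C)(C)C | intermediate
6 | 5-methoxybenzene-1,3-diol | COc1cc(O)cc(O)c1 | starting material
7 | 1-methoxy-3,5-bis(methoxymethoxy)benzene | COCOc1cc(OC)cc(OCOC)c1 | intermediate
8 | [4-methoxy-2,6-bis(methoxymethoxy)phenyl]lithium | [Li]c1c(OCOC)cc(OC)cc1OCOC | intermediate (not isolated)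
9 | (2R,3R)-3-[(tert-butyldiphenylsilyl)oxy]-1-[4-methoxy-2,6-bis(methoxymethoxy)phenyl]-2-methylbutan-1-one | COCOc1cc(OC)cc(OCOC)c1C(=O)[C@H](C)[C@@H](C)O[Si](c1ccccc1)(c1ccccc1)C(C)(C)C | intermediate
10 | (2R,3R)-3-[(tert-butyldiphenylsilyl)oxy]-1-(2,6-dihydroxy-4-methoxyphenyl)-2-methylbutan-1-one | COc1cc(O)c(C(=O)[C@H](C)[C@@H](C)O[Si](c2ccccc2)(c2ccccc2)C(C)(C)C)c(O)c1 | intermediate
11 | oct-2-ynal | CCCCCC#CC=O | starting material
12 | (4R)-8-{(2R,3R)-3-[(tert-butyldiphenylsilyl)oxy]-2-methylbutanoyl}-7-hydroxy-5-methoxy-4-pentylchroman-2-one | CCCCC[C@@H]1CC(=O)Oc2c1c(OC)cc(O)c2C(=O)[C@H](C)[C@@H](C)O[Si](c1ccccc1)(c1ccccc1)C(C)(C)C | intermediate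
13 | 2-methylbut-3-en-2-ol | CC(C)(O)C=C | starting material
14 | lithium 2-methylbut-3-en-2-olate | [Li]OC(C)(C)C=C | intermediate (not isolated)
15 | tert-butyl 2-methylbut-3-en-2-yl carbonate | CC(C)(C)OC(=O)OC(C)(C)C=C | intermediate
16 | (4R)-8-{(2R,3R)-3-[(tert-butyldiphenylsilyl)oxy]-2-methylbutanoyl}-5-methoxy-7-[(2-methylbut-3-en-2-yl)oxy]-4-pentylchroman-2-one | CCCCC[C@@H]1CC(=O)Oc2c1c(OC)cc(OC(C)(C)C=C)c2C(=O)[C@H](C)[C@@H](C)O[Si](c1ccccc1)(c1ccccc1)C(C)(C)C | intermediate
17 | (4R)-8-{(2R,3R)-3-[(tert-butyldiphenylsilyl)oxy]-2-methylbutanoyl}-7-hydroxy-5-methoxy-6-(3-methylbut-2-en-1-yl)-4-pentylchroman-2-one | CCCCC[C@@H]1CC(=O)Oc2c1c(OC)c(CC=C(C)C)c(O)c2C(=O)[C@H](C)[C@@H](C)O[Si](c1ccccc1)(c1ccccc1)C(C)(C)C | intermediate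
18 | (4R)-7-hydroxy-8-[(2R,3R)-3-hydroxy-2-methylbutanoyl]-5-methoxy-6-(3-methylbut-2-en-1-yl)-4-pentylchroman-2-one | CCCCC[C@@H]1CC(=O)Oc2c1c(OC)c(CC=C(C)C)c(O)c2C(=O)[C@H](C)[C@@H](C)O | intermediate
19 | tricyclic keto lactone (delta-lactone of 21 onto its C5 oxygen; cis-(2S,3R)-dimethylchromanone ring, (R)-pentyl-bearing dihydrocoumarin ring) | CCCCC[C@@H]1CC(=O)Oc2c1c(OC)c(CC=C(C)C)c1O[C@@H](C)[C@@H](C)C(=O)c21 | intermediate
20 | trimethylstannyl (3R)-3-[(2S,3R)-5-hydroxy-7-methoxy-2,3-dimethyl-8-(3-methylbut-2-en-1-yl)-4-oxo-3,4-dihydro-2H-chromen-6-yl]octanoate | CCCCC[C@H](CC(=O)O[Sn](C)(C)C)c1c(O)c2c(c(CC=C(C)C)c1OC)O[C@@H](C)[C@@H](C)C2=O | intermediate (not isolated)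
21 | (3R)-3-[(2S,3R)-5-hydroxy-7-methoxy-2,3-dimethyl-8-(3-methylbut-2-en-1-yl)-4-oxo-3,4-dihydro-2H-chromen-6-yl]octanoic acid | CCCCC[C@H](CC(=O)O)c1c(O)c2c(c(CC=C(C)C)c1OC)O[C@@H](C)[C@@H](C)C2=O | target

## Step count and risks

Total: 13 steps. Longest linear sequence: 11 steps (1 to 21 through steps 1, 2, 3, 5, 6, 7, 9, 10, 11, 12, 13). Steps 4 and 8 are side branches.

**Step 7 (key step).**
- Risk: the chelated acylphloroglucinol may add too slowly to the acyl azolium, so that self-condensation or redox esterification of the ynal takes over. Face discrimination may also be incomplete with an aliphatic beta substituent.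
- Fallback, from 10 back to 12: iminium-catalysed Friedel–Crafts alkylation and hemiacetalisation of 10 with (E)-oct-2-enal and a diarylprolinol silyl ether should give the 2-hydroxychroman (lactol) F1. Oxidation with TEMPO/PhI(OAc)2 returns to 12.

**Step 12.**
- Risk: beta-elimination of the activated alcohol towards the enone, followed by unselective oxa-Michael closure. This would lose control of C2 and scramble cis and trans.
- Fallback, from 18 back to 19: Dess–Martin oxidation to the beta-diketone F2, then mild acid cyclodehydration (AcOH, 50 °C) to the 2,3-dimethylchromone F3. Asymmetric conjugate reduction with CuH (Cu(OAc)2, chiral bisphosphine, (EtO)2MeSiH, tBuOH) sets C2 under catalyst control, and protonation of the enolate anti to the 2-methyl group is expected to give the cis ring of 19. The ring is then formed by hydride delivery to a flat chromone instead of substitution at carbon.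

**Step 13.**
- Risk: enolisation at C3 or ring opening and re-closure of the chromanone at the temperature the tin reagent needs, leading to the trans isomer. Re-lactonisation on acidic work-up is a second concern.
- Fallback, from 19 back to 21: acid-catalysed transesterification with allyl alcohol (camphorsulfonic acid cat., rt) gives the allyl ester F4. Deallylation with Pd(PPh3)4 and PhSiH3 is fully non-basic and gives 21.

**Step 9.**
- Risk: sluggish O-alkylation of the hindered, chelated phenol. Palladium-mediated re-ionisation of the tertiary ether could return it to the linear O-prenyl ether, whose Claisen shift would give the wrong (1,1-dimethylallyl) isomer. Loss of isoprene is also possible.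
- Fallback, from 12 back to 17: iodination of the only free ring CH with N-iodosuccinimide gives the aryl iodide F5. Stille coupling with tributyl(3-methylbut-2-enyl)stannane and Pd(PPh3)4 (DMF, 80 °C) gives 17 directly and skips 16 and step 10.

**Step 5.**
- Risk: slow addition of the di-ortho-substituted aryllithium to the branched, hindered Weinreb amide. Alpha-deprotonation (epimerisation, loss of silanolate) or N–O cleavage of the amide could then compete.
- Fallback, from 5 back to 9: reduction of 5 with iBu2AlH (−78 °C) gives the aldehyde F6. Addition of 8 gives the carbinol F7 as an inconsequential epimer mixture at the new centre, and Dess–Martin oxidation gives 9.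

## Further compounds

F1 | step 7 | (4R)-8-{(2R,3R)-3-[(tert-butyldiphenylsilyl)oxy]-2-methylbutanoyl}-5-methoxy-4-pentylchroman-2,7-diol (lactol, anomer mixture) | CCCCC[C@@H]1CC(O)Oc2c1c(OC)cc(O)c2C(=O)[C@H](C)[C@@H](C)O[Si](c1ccccc1)(c1ccccc1)C(C)(C)C
F2 | step 12 | (4R)-7-hydroxy-5-methoxy-6-(3-methylbut-2-en-1-yl)-8-(2-methyl-3-oxobutanoyl)-4-pentylchroman-2-one (alpha centre enolisable, unspecified) | CCCCC[C@@H]1CC(=O)Oc2c1c(OC)c(CC=C(C)C)c(O)c2C(=O)C(C)C(C)=O
F3 | step 12 | chromone lactone: (4R)-5-methoxy-6-(3-methylbut-2-en-1-yl)-4-pentylchroman-2-one with a 2,3-dimethyl-4-pyranone ring fused across C7–C8 | CCCCC[C@@H]1CC(=O)Oc2c1c(OC)c(CC=C(C)C)c1OC(C)=C(C)C(=O)c21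
F4 | step 13 | allyl (3R)-3-[(2S,3R)-5-hydroxy-7-methoxy-2,3-dimethyl-8-(3-methylbut-2-en-1-yl)-4-oxo-3,4-dihydro-2H-chromen-6-yl]octanoate | CCCCC[C@H](CC(=O)OCC=C)c1c(O)c2c(c(CC=C(C)C)c1OC)O[C@@H](C)[C@@H](C)C2=O
F5 | step 9 | (4R)-8-{(2R,3R)-3-[(tert-butyldiphenylsilyl)oxy]-2-methylbutanoyl}-7-hydroxy-6-iodo-5-methoxy-4-pentylchroman-2-one | CCCCC[C@@H]1CC(=O)Oc2c1c(OC)c(I)c(O)c2C(=O)[C@H](C)[C@@H](C)O[Si](c1ccccc1)(c1ccccc1)C(C)(C)C
F6 | step 5 | (2R,3R)-3-[(tert-butyldiphenylsilyl)oxy]-2-methylbutanal | O=C[C@H](C)[C@@H](C)O[Si](c1ccccc1)(c1ccccc1)C(C)(C)C
F7 | step 5 | (2S,3R)-3-[(tert-butyldiphenylsilyl)oxy]-1-[4-methoxy-2,6-bis(methoxymethoxy)phenyl]-2-methylbutan-1-ol (epimer mixture at C1) | COCOc1cc(OC)cc(OCOC)c1C(O)[C@H](C)[C@@H](C)O[Si](c1ccccc1)(c1ccccc1)C(C)(C)C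
A1 | alternative 1 | 5,7-dihydroxy-4-pentylcoumarin | CCCCCC1=CC(=O)Oc2cc(O)cc(O)c12
A2 | alternative 1 | coumarin–chromanone: 5-methoxy-6-(3-methylbut-2-en-1-yl)-4-pentylcoumarin with a 2,3-dimethyl-2,3-dihydropyran-4-one ring fused across C7–C8 (stereoisomer mixture) | CCCCCC1=CC(=O)Oc2c1c(OC)c(CC=C(C)C)c1OC(C)C(C)C(=O)c21
A3 | alternative 2 | [2-methoxy-4,6-bis(methoxymethoxy)-3-(3-methylbut-2-en-1-yl)phenyl]boronic acid | COCOc1cc(OCOC)c(CC=C(C)C)c(OC)c1B(O)O
A4 | alternative 2 | tert-butyl (E)-oct-2-enoate | CCCCC/C=C/C(=O)OC(C)(C)C
A5 | alternative 2 | tert-butyl (3R)-3-[2-methoxy-4,6-bis(methoxymethoxy)-3-(3-methylbut-2-en-1-yl)phenyl]octanoate | CCCCC[C@H](CC(=O)OC(C)(C)C)c1c(OCOC)cc(OCOC)c(CC=C(C)C)c1OC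
A6 | alternative 3 | coumarin–chromone: 5-methoxy-6-(3-methylbut-2-en-1-yl)-4-pentylcoumarin with a 2,3-dimethyl-4-pyranone ring fused across C7–C8 | CCCCCC1=CC(=O)Oc2c1c(OC)c(CC=C(C)C)c1OC(C)=C(C)C(=O)c21
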